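**Retrosynthetic overview**
1. The last skeletal disconnection is the depside C(=O)–O bond between the ring A acid (carboxyl on C1) and the C4 hydroxyl of ring B. Ring B is bought intact as methyl 3-methylorsellinate and carried as its benzyl ester, so that hydrogenolysis and desilylation finish the synthesis.
2. The carboxyl carbon on ring A C1 comes from magnesium-directed ortho-formylation of a C2 phenol, followed by O-methylation and Pinnick oxidation.
3. The route rests on this feature: ring A carries oxygen on C2 and C4 (meta to each other) with the hydroxymethyl carbon on C3 between them, methyl on C6 and hydrogen on C5. A vinylketene and a 1-alkoxyalkyne give exactly this pattern, so ring A is cut at C2–C3 and C4–C5 into 3-methylcyclobut-2-en-1-one and 1-methoxy-3-(triisopropylsilyloxy)prop-1-yne.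
4. The cyclobutenone comes from dichloroketene and propyne; the alkyne comes from chloroacetaldehyde dimethyl acetal through lithium methoxyacetylide and formaldehyde.
5. Order of ring formation: ring A is the only ring built (step 5); ring B is never formed or opened.

Key step: step 5

Remark on the chemistry: the target has no stereocentre. Ring A is numbered from the carbon bearing the ester carbonyl (C1; C2 OMe, C3 CH2OH, C4 OMe, C5 H, C6 CH3) and ring B from the carbon bearing CO2H. A triisopropylsilyl ether is assumed as the protecting group of the C3 hydroxymethyl oxygen throughout.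

**Route**

Step 1
Reactants: 1 trichloroacetyl chloride; 2 propyne
Product: 4 4,4-dichloro-3-methylcyclobut-2-en-1-one, via dichloroketene 3 (not isolated)
Conditions: Zn(Cu), Et2O–DME, excess propyne, dry-ice condenser, 0 °C → rt
Reagents that add atoms: none
Why: Zinc reduces 1 to dichloroketene 3, which should undergo the thermal ketene–alkyne (2+2) cycloaddition with propyne, the unsubstituted alkyne carbon bonding to the ketene carbonyl carbon so that the methyl group ends on C3 of the cyclobutenone.

Step 2
Reactants: 4 4,4-dichloro-3-methylcyclobut-2-en-1-one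
Product: 5 3-methylcyclobut-2-en-1-one
Conditions: Zn dust, AcOH, TMEDA, EtOH, 0 °C → rt; careful distillation
Reagents that add atoms: none
Why: Zinc in buffered acetic acid should remove both chlorine atoms of the alpha,alpha-dichloroketone by reductive dehalogenation through the zinc enolate, with TMEDA keeping the medium mild enough for the strained enone.

Step 3
Reactants: 6 chloroacetaldehyde dimethyl acetal
Product: 9 3-methoxyprop-2-yn-1-ol, via 1-chloro-2-methoxyethene 7 (not isolated), via lithium methoxyacetylide 8 (not isolated)
Conditions: LiNEt2 (from n-BuLi and Et2NH, 3.1 equiv), THF, 0 °C; then (CH2O)n (excess), −78 °C → rt; H2O work-up, no acid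
Reagents that add atoms: paraformaldehyde (as formaldehyde), C=O
Why: Three equivalents of amide base should eliminate methanol and then HCl from the chloroacetal and deprotonate the resulting methoxyethyne, and the lithium acetylide then adds to formaldehyde (acetylide 1,2-addition), the non-acidic work-up avoiding Meyer–Schuster-type rearrangement of the alkoxyalkynyl carbinol.

Step 4
Reactants: 9 3-methoxyprop-2-yn-1-ol
Product: 10 1-methoxy-3-(triisopropylsilyloxy)prop-1-yne
Conditions: TIPSCl, imidazole, DMF, 0 °C → rt; chromatography on Et3N-deactivated silica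
Reagents that add atoms: chlorotriisopropylsilane (TIPSCl), CC(C)[Si](Cl)(C(C)C)C(C)C
Why: Imidazole-promoted silylation of a primary alcohol is reliable, and the basic medium suits the acid-labile ynol ether.

Step 5
Reactants: 5 3-methylcyclobut-2-en-1-one; 10 1-methoxy-3-(triisopropylsilyloxy)prop-1-yne
Product: 15 3-methoxy-5-methyl-2-(triisopropylsilyloxymethyl)phenol, via vinylketene 11 (not isolated), via isopropenylcyclobutenone 12 (not isolated), via dienylketene 13 (not isolated), via cyclohexadienone 14 (not isolated)
Conditions: toluene, 80 °C then 110 °C, sealed tube; then K2CO3, MeOH, rt (returns phenol from any ketene-acylated aryl ester)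
Reagents that add atoms: none
Why: Heating should open 5 by a four-electron electrocyclic reaction to vinylketene 11, whose ketene C=C adds ynol ether 10 in a (2+2) cycloaddition to give 12; 12 opens again, reversibly, to dienylketene 13, which closes ring A by a thermal disrotatory six-electron electrocyclization between the ketene carbon and the terminal CH2 (re-forming the C1–C2 bond of ring A) to give 14, and 14 tautomerises to the phenol. The closest known reaction type is the Danheiser benzannulation of cyclobutenones with 1-alkoxyalkynes and siloxyalkynes, which gives resorcinol monoethers with the alkyne substituent between the two oxygens. The new skeletal bonds are ring A C2–C3 (ketene carbonyl carbon to the alkyne carbon remote from oxygen) and C4–C5 (ketene alpha carbon to the oxygen-bearing alkyne carbon). No stereocentre is formed. The selectivity needed is the regiochemistry of the (2+2) step, and the polarisation of the ynol ether secures it: the methoxy oxygen makes the remote carbon, the one carrying CH2OSi, nucleophilic, so it bonds to the electrophilic ketene carbonyl carbon and the methoxy carbon ends meta to the phenol oxygen, leaving one free ortho carbon (the future C1). The methoxy group has no beta hydrogen, so the retro-ene loss of alkene that limits ethoxy- and tert-butoxyalkynes at these temperatures cannot occur, and the bulky silyl ether keeps the propargylic oxygen inert.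

Step 6
Reactants: 15 3-methoxy-5-methyl-2-(triisopropylsilyloxymethyl)phenol
Product: 17 2-hydroxy-4-methoxy-6-methyl-3-(triisopropylsilyloxymethyl)benzaldehyde, via salicyl alcohol 16 (not isolated)
Conditions: MgCl2, Et3N, (CH2O)n, MeCN, reflux; then cold 1 M HCl
Reagents that add atoms: paraformaldehyde (as formaldehyde), C=O
Why: In this Casnati–Skattebøl ortho-formylation the magnesium phenoxide should deliver formaldehyde to the only free ortho carbon (also para to the methoxy group), and the magnesium benzylic alkoxide of 16 is oxidised to the aldehyde by hydride transfer to a second formaldehyde.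

Step 7
Reactants: 17 2-hydroxy-4-methoxy-6-methyl-3-(triisopropylsilyloxymethyl)benzaldehyde
Product: 18 2,4-dimethoxy-6-methyl-3-(triisopropylsilyloxymethyl)benzaldehyde
Conditions: MeI, K2CO3, DMF, rt → 40 °C
Reagents that add atoms: iodomethane, CI
Why: Williamson ether synthesis on the phenoxide of a salicylaldehyde is routine, and the aldehyde and silyl ether are inert to carbonate.

Step 8
Reactants: 18 2,4-dimethoxy-6-methyl-3-(triisopropylsilyloxymethyl)benzaldehyde
Product: 19 2,4-dimethoxy-6-methyl-3-(triisopropylsilyloxymethyl)benzoic acid
Conditions: NaClO2, NaH2PO4, 2-methylbut-2-ene, t-BuOH–H2O, rt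
Reagents that add atoms: sodium chlorite, [Na+].[O-]Cl=O
Why: Pinnick oxidation should convert the hindered, electron-rich aldehyde into the acid, with 2-methylbut-2-ene intercepting HOCl before it chlorinates ring A C5 and the phosphate buffer sparing the silyl ether.

Step 9
Reactants: 20 methyl 3-methylorsellinate (methyl 2,4-dihydroxy-3,6-dimethylbenzoate)
Product: 21 2,4-dihydroxy-3,6-dimethylbenzoic acid
Conditions: conc. H2SO4, 0 °C → rt, short time; then ice water
Reagents that add atoms: water, O
Why: Acyl–oxygen cleavage through the acylium ion (AAC1 ester hydrolysis) is the established way to hydrolyse a di-ortho-substituted, electron-rich benzoate that resists saponification, and the low temperature should keep the beta-resorcylic acid from decarboxylating.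

Step 10
Reactants: 21 2,4-dihydroxy-3,6-dimethylbenzoic acid
Product: 22 benzyl 2,4-dihydroxy-3,6-dimethylbenzoate
Conditions: BnBr, KHCO3, DMF, rt
Reagents that add atoms: benzyl bromide, BrCc1ccccc1
Why: Bicarbonate deprotonates only the carboxylic acid, so SN2 O-alkylation of the carboxylate should give the benzyl ester and leave both phenols free.

Step 11
Reactants: 19 2,4-dimethoxy-6-methyl-3-(triisopropylsilyloxymethyl)benzoic acid; 22 benzyl 2,4-dihydroxy-3,6-dimethylbenzoate
Product: 24 benzyl 4-[2,4-dimethoxy-6-methyl-3-(triisopropylsilyloxymethyl)benzoyloxy]-2-hydroxy-3,6-dimethylbenzoate, via acid chloride 23 (not isolated)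
Conditions: 1-chloro-N,N,2-trimethylprop-1-en-1-amine, CH2Cl2, 0 °C → rt; then 22, Et3N, DMAP (cat.), CH2Cl2, 0 °C → rt
Reagents that add atoms: none
Why: The alpha-chloroenamine makes the hindered acid chloride under neutral conditions that spare the silyl ether, and DMAP-catalysed acylation should occur at the ring B C4 hydroxyl because the C2 hydroxyl is hydrogen-bonded to the ester carbonyl and flanked on both sides.

Step 12
Reactants: 24 benzyl 4-[2,4-dimethoxy-6-methyl-3-(triisopropylsilyloxymethyl)benzoyloxy]-2-hydroxy-3,6-dimethylbenzoate
Product: 25 4-[2,4-dimethoxy-6-methyl-3-(triisopropylsilyloxymethyl)benzoyloxy]-2-hydroxy-3,6-dimethylbenzoic acid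
Conditions: H2 (1 atm), 10% Pd/C, EtOAc, rt; stopped when 24 is consumed
Reagents that add atoms: none
Why: Catalytic hydrogenolysis should cleave the benzyl ester O–CH2 bond much faster than the benzylic C–O bond of the bulky silyl ether in a neutral aprotic solvent, and the aryl ester is inert.

Step 13
Reactants: 25 4-[2,4-dimethoxy-6-methyl-3-(triisopropylsilyloxymethyl)benzoyloxy]-2-hydroxy-3,6-dimethylbenzoic acid
Product: 26 4-[3-(hydroxymethyl)-2,4-dimethoxy-6-methylbenzoyloxy]-2-hydroxy-3,6-dimethylbenzoic acid (CNP0372912.0)
Conditions: HF·pyridine, pyridine, THF, 0 °C → rt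
Reagents that add atoms: none
Why: Fluoride-mediated desilylation in a pyridine-buffered medium should avoid both base-promoted cleavage of the aryl ester and acid-promoted ionisation of the electron-rich benzylic alcohol, which cannot lactonise because it is meta to the ester carbonyl.

**Compound list**
1 | trichloroacetyl chloride | ClC(=O)C(Cl)(Cl)Cl | starting material
2 | propyne | CC#C | starting material
3 | dichloroketene | ClC(Cl)=C=O | intermediate
4 | 4,4-dichloro-3-methylcyclobut-2-en-1-one | CC1=CC(=O)C1(Cl)Cl | intermediate
5 | 3-methylcyclobut-2-en-1-one | CC1=CC(=O)C1 | intermediate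
6 | chloroacetaldehyde dimethyl acetal (2-chloro-1,1-dimethoxyethane) | COC(CCl)OC | starting material
7 | 1-chloro-2-methoxyethene (mixture of geometric isomers) | COC=CCl | intermediate
8 | lithium methoxyacetylide | COC#C[Li] | intermediate
9 | 3-methoxyprop-2-yn-1-ol | COC#CCO | intermediate
10 | 1-methoxy-3-(triisopropylsilyloxy)prop-1-yne | COC#CCO[Si](C(C)C)(C(C)C)C(C)C | intermediate
11 | 3-methylbuta-1,3-dien-1-one (vinylketene) | C=C(C)C=C=O | intermediate
12 | 3-methoxy-4-(prop-1-en-2-yl)-2-(triisopropylsilyloxymethyl)cyclobut-2-en-1-one (racemic, transient) | COC1=C(CO[Si](C(C)C)(C(C)C)C(C)C)C(=O)C1C(C)=C | intermediate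
13 | (3E)-3-methoxy-5-methyl-2-(triisopropylsilyloxymethyl)hexa-1,3,5-trien-1-one (dienylketene) | CO/C(=C/C(C)=C)C(CO[Si](C(C)C)(C(C)C)C(C)C)=C=O | intermediate
14 | 3-methoxy-5-methyl-2-(triisopropylsilyloxymethyl)cyclohexa-2,4-dien-1-one | COC1=C(CO[Si](C(C)C)(C(C)C)C(C)C)C(=O)CC(C)=C1 | intermediate
15 | 3-methoxy-5-methyl-2-(triisopropylsilyloxymethyl)phenol | COc1cc(C)cc(O)c1CO[Si](C(C)C)(C(C)C)C(C)C | intermediate
16 | 2-(hydroxymethyl)-5-methoxy-3-methyl-6-(triisopropylsilyloxymethyl)phenol (as its magnesium salt) | COc1cc(C)c(CO)c(O)c1CO[Si](C(C)C)(C(C)C)C(C)C | intermediate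
17 | 2-hydroxy-4-methoxy-6-methyl-3-(triisopropylsilyloxymethyl)benzaldehyde | COc1cc(C)c(C=O)c(O)c1CO[Si](C(C)C)(C(C)C)C(C)C | intermediate
18 | 2,4-dimethoxy-6-methyl-3-(triisopropylsilyloxymethyl)benzaldehyde | COc1cc(C)c(C=O)c(OC)c1CO[Si](C(C)C)(C(C)C)C(C)C | intermediate
19 | 2,4-dimethoxy-6-methyl-3-(triisopropylsilyloxymethyl)benzoic acid | COc1cc(C)c(C(=O)O)c(OC)c1CO[Si](C(C)C)(C(C)C)C(C)C | intermediate
20 | methyl 3-methylorsellinate (methyl 2,4-dihydroxy-3,6-dimethylbenzoate) | COC(=O)c1c(C)cc(O)c(C)c1O | starting material
21 | 2,4-dihydroxy-3,6-dimethylbenzoic acid | OC(=O)c1c(C)cc(O)c(C)c1O | intermediate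
22 | benzyl 2,4-dihydroxy-3,6-dimethylbenzoate | O=C(OCc1ccccc1)c1c(C)cc(O)c(C)c1O | intermediate
23 | 2,4-dimethoxy-6-methyl-3-(triisopropylsilyloxymethyl)benzoyl chloride | COc1cc(C)c(C(Cl)=O)c(OC)c1CO[Si](C(C)C)(C(C)C)C(C)C | intermediate
24 | benzyl 4-[2,4-dimethoxy-6-methyl-3-(triisopropylsilyloxymethyl)benzoyloxy]-2-hydroxy-3,6-dimethylbenzoate | COc1cc(C)c(C(=O)Oc2cc(C)c(C(=O)OCc3ccccc3)c(O)c2C)c(OC)c1CO[Si](C(C)C)(C(C)C)C(C)C | intermediate
25 | 4-[2,4-dimethoxy-6-methyl-3-(triisopropylsilyloxymethyl)benzoyloxy]-2-hydroxy-3,6-dimethylbenzoic acid | COc1cc(C)c(C(=O)Oc2cc(C)c(C(=O)O)c(O)c2C)c(OC)c1CO[Si](C(C)C)(C(C)C)C(C)C | intermediate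
26 | 4-[3-(hydroxymethyl)-2,4-dimethoxy-6-methylbenzoyloxy]-2-hydroxy-3,6-dimethylbenzoic acid (CNP0372912.0) | COc1cc(C)c(C(=O)Oc2cc(C)c(C(=O)O)c(O)c2C)c(OC)c1CO | target

**Step count**
Total steps: 13. Longest linear sequence: 9 steps (1, 2, 5, 6, 7, 8, 11, 12, 13; the branch through 3 and 4 is equally long; the ring B branch 9, 10, 11, 12, 13 has 5 steps).

**Steps most likely to fail, with fallbacks**

Step 5 (key benzannulation). At the temperature needed to open the cyclobutenone, the vinylketene may be consumed by dimerisation or by O-acylation of the product phenol, and the volatile cyclobutenone may be lost before it reacts. The fallback sets out from alkyne 10 and comes back to the route at phenol 15. It generates the same vinylketene at room temperature by a photochemical Wolff rearrangement (the second-generation form of the benzannulation) instead of by thermal opening of a cyclobutenone. Commercial 3-methylbut-3-en-2-one F1 is trifluoroacetylated at its methyl group (LiN(SiMe3)2, CF3CO2CH2CF3, THF, −78 °C) to 1,1,1-trifluoro-5-methylhex-5-ene-2,4-dione F2. Detrifluoroacetylative diazo transfer (MsN3, Et3N, H2O, MeCN, rt) should then give 1-diazo-3-methylbut-3-en-2-one F3. Irradiation of F3 with 10 in CH2Cl2 at room temperature should expel N2 and give vinylketene 11, which follows the same path through 12, 13 and 14; brief heating at 80 °C completes the electrocyclic steps to 15. This fallback also removes the dependence on steps 1 and 2.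

Step 3 (acetylide formation and hydroxymethylation). Diethylamine and lithium methoxide in the flask may compete for formaldehyde, and the small, water-soluble, acid-labile propargylic alcohol may be lost or rearranged during isolation. The fallback sets out from acetal 6 and comes back at silyl ether 10. It replaces formaldehyde addition by alkylation of an amine-free acetylide with a silyloxymethyl electrophile, so that alcohol 9 is never handled. Acetal 6 with NaNH2 (3 equiv) in liquid NH3 should give sodium methoxyacetylide F4, which is protonated with cold brine and distilled as methoxyethyne F5. Deprotonation of F5 with n-BuLi in THF at −78 °C gives lithium methoxyacetylide 8 free of amine and alkoxide. Alkylation of 8 with commercial (triisopropylsilyloxy)methyl chloride F6 (−78 °C → 0 °C) should give 10 directly, so step 4 is bypassed.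

Step 6 (ortho-formylation). C–C bond formation at the only free ortho carbon, which is flanked by the methyl group, may be sluggish, and on prolonged heating the magnesium phenoxide may expel silanolate from the neighbouring benzylic position (ortho-quinone methide formation). The fallback sets out from phenol 15 and comes back at acid 19. It introduces the carboxyl carbon through an aryllithium instead of a formyl group. O-Methylation first (MeI, K2CO3, DMF) gives 1,3-dimethoxy-5-methyl-2-(triisopropylsilyloxymethyl)benzene F7, whose two free ring positions are equivalent by symmetry. Ring bromination with NBS in MeCN at 0 °C in the dark should therefore give a single monobromide, 1-bromo-2,4-dimethoxy-6-methyl-3-(triisopropylsilyloxymethyl)benzene F8. Bromine–lithium exchange (n-BuLi, THF, −78 °C) gives [2,4-dimethoxy-6-methyl-3-(triisopropylsilyloxymethyl)phenyl]lithium F9. Quenching F9 with CO2 and working up with aqueous NH4Cl should give acid 19, bypassing 17 and 18 (steps 7 and 8).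

**Further compounds**
F1 | step 5 | 3-methylbut-3-en-2-one | CC(=O)C(C)=C
F2 | step 5 | 1,1,1-trifluoro-5-methylhex-5-ene-2,4-dione | C=C(C)C(=O)CC(=O)C(F)(F)F
F3 | step 5 | 1-diazo-3-methylbut-3-en-2-one | C=C(C)C(=O)C=[N+]=[N-]
F4 | step 3 | sodium methoxyacetylide | COC#C[Na]
F5 | step 3 | methoxyethyne | COC#C
F6 | step 3 | (triisopropylsilyloxy)methyl chloride | ClCO[Si](C(C)C)(C(C)C)C(C)C
F7 | step 6 | 1,3-dimethoxy-5-methyl-2-(triisopropylsilyloxymethyl)benzene | COc1cc(C)cc(OC)c1CO[Si](C(C)C)(C(C)C)C(C)C
F8 | step 6 | 1-bromo-2,4-dimethoxy-6-methyl-3-(triisopropylsilyloxymethyl)benzene | COc1cc(C)c(Br)c(OC)c1CO[Si](C(C)C)(C(C)C)C(C)C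
F9 | step 6 | [2,4-dimethoxy-6-methyl-3-(triisopropylsilyloxymethyl)phenyl]lithium | COc1cc(C)c([Li])c(OC)c1CO[Si](C(C)C)(C(C)C)C(C)C
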